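**Retrosynthetic overview**

1. Ring B is a cyclohexene whose C7=C8 double bond lies 1,4 across the ring from the C5–C10 bond. This is a Diels–Alder retron: diene C6=C7–C8=C9, dienophile C5=C10.
2. H-5 and the C10 methyl are trans, so ring A cannot sit on the dienophile. It is opened at C1/C2 into the (E)-enal 3 (C1 = CHO, allyl arm on C4). C9 is kept sp2 as the central carbon of a 2-silyloxy vinylallene, so no endo/exo question arises and H-9 is delivered later.
3. Ring order: ring B by the cycloaddition (step 5), then ring A by ring-closing metathesis (step 7, saturated in step 11), giving (−)-drimenol 16.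
4. The C11–C12 bond is made by lithiation–borylation of carbamate 25 with drimenyl boronate 18. (+)-Sparteine sets C12; C13 comes from a Ru–BINAP hydrogenation of a geranylarene-derived allylic alcohol.
5. Endgame: O-sulfation of C12–OH, then unmasking of the hydroquinone (CAN, dithionite).

Key step: step 5

**Remarks on the chemistry**

- Sulfate monoesters 30–32 are written as neutral hydrogen sulfates, as in the target; in practice they would be handled as sodium salts and acidified only at the end.
- The bicyclic core carries drimane numbers (C1–C10, C11 = CH2 on C9). The chain continues C12 (carbinol), C13 (CHCH3), C14–C16, C17 (=C–CH3), C18, C19 (ArCH2).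

**Route**

Step 1
Reactants: 1 2,2-dimethylpent-4-enal; 2 2-(triphenyl-λ5-phosphanylidene)propanal
Product: 3 (2E)-2,4,4-trimethylhepta-2,6-dienal
Conditions: toluene, 110 °C
Reagents that add atoms: none
Why: Wittig olefination of a non-enolisable neopentyl aldehyde with a stabilised formyl ylide should give the (E)-enal, with the tert-alkyl group trans to CHO.

Step 2
Reactants: 4 1-bromobut-2-yne; 5 acetaldehyde
Product: 6 (±)-3-methylpenta-3,4-dien-2-ol
Conditions: In powder, THF/H2O, 0 °C → rt
Reagents that add atoms: none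
Why: Indium-mediated Barbier reaction of a γ-substituted propargyl bromide proceeds by SE2′ to the allenyl carbinol; the racemic carbinol centre is removed in step 3.

Step 3
Reactants: 6 (±)-3-methylpenta-3,4-dien-2-ol
Product: 7 3-methylpenta-3,4-dien-2-one
Conditions: Dess–Martin periodinane, NaHCO3, CH2Cl2, 0 °C
Reagents that add atoms: none
Why: Buffered Dess–Martin oxidation of an allenic secondary alcohol gives the allenyl methyl ketone without base-induced isomerisation.

Step 4
Reactants: 7 3-methylpenta-3,4-dien-2-one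
Product: 8 tert-butyl(dimethyl)[(3-methylpenta-1,3,4-trien-2-yl)oxy]silane
Conditions: TBSOTf, Et3N, Et2O, −78 → 0 °C
Reagents that add atoms: tert-butyldimethylsilyl trifluoromethanesulfonate, CC(C)(C)[Si](C)(C)OS(=O)(=O)C(F)(F)F
Why: Soft enolisation/O-silylation of the methyl ketone on its only α-CH3 gives the cross-conjugated 2-silyloxy vinylallene.

Step 5
Reactants: 3 (2E)-2,4,4-trimethylhepta-2,6-dienal; 8 tert-butyl(dimethyl)[(3-methylpenta-1,3,4-trien-2-yl)oxy]silane
Product: 9 (1S,6S)-4-[tert-butyl(dimethyl)silyl]oxy-1,3-dimethyl-2-methylidene-6-(2-methylpent-4-en-2-yl)cyclohex-3-ene-1-carbaldehyde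
Conditions: (S)-B-(o-tolyl)-diphenylprolinol oxazaborolidine activated with AlBr3 (10 mol %), 8 (1.5 equiv), CH2Cl2, −78 → −40 °C
Reagents that add atoms: none
Why: Lewis-acid-catalysed, concerted but asynchronous [4+2] cycloaddition (Diels–Alder) in which the silyloxy-activated CH2 terminus C6 bonds to the β-carbon C5 of the complexed enal and the sp-hybridised allene carbon C9 closes onto the α-carbon C10. The closest known reaction types are the oxazaborolidinium-catalysed Diels–Alder reactions of 2-silyloxydienes with α-substituted enals and the Diels–Alder reactions of vinylallenes. Ring B is closed by intermolecular [4+2] annulation, both σ-bonds forming on one face of the dienophile. The relative configuration of C5 and C10 (C4 cis to the C10 methyl, hence H-5 trans to it once C1 and C4 are joined) follows stereospecifically from the (E)-geometry of 3, and the quaternary C10 is formed directly. The absolute configuration is controlled by the catalyst, which must expose the Re face of C-2 of the enal; the (S)-catalyst is assigned from the formyl C–H···O binding model, and its antipode would be used if the first run showed the opposite sense. The step needs regioselectivity, secured by the 2-silyloxy group, and periselectivity, secured because C9 becomes an exocyclic sp2 carbon (no endo/exo issue) and the new C11=C9–C8=C7 diene is locked s-trans and cannot add a second dienophile.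

Step 6
Reactants: 9 (1S,6S)-4-[tert-butyl(dimethyl)silyl]oxy-1,3-dimethyl-2-methylidene-6-(2-methylpent-4-en-2-yl)cyclohex-3-ene-1-carbaldehyde
Product: 10 tert-butyl{[(4S,5S)-4-ethenyl-2,4-dimethyl-3-methylidene-5-(2-methylpent-4-en-2-yl)cyclohex-1-en-1-yl]oxy}dimethylsilane
Conditions: Ph3PCH3Br, KHMDS, THF, 0 °C → rt
Reagents that add atoms: methyltriphenylphosphonium bromide, C[P+](c1ccccc1)(c1ccccc1)c1ccccc1.[Br-]
Why: Wittig methylenation of the non-enolisable quaternary aldehyde turns C1 into a vinyl group; the silyl enol ether is stable to the ylide.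

Step 7
Reactants: 10 tert-butyl{[(4S,5S)-4-ethenyl-2,4-dimethyl-3-methylidene-5-(2-methylpent-4-en-2-yl)cyclohex-1-en-1-yl]oxy}dimethylsilane
Product: 11 (5S,10S)-7-[tert-butyl(dimethyl)silyl]oxydrima-1,7,9(11)-triene
Conditions: Grubbs II (5 mol %), CH2Cl2, 40 °C
Reagents that add atoms: none
Why: Ring-closing metathesis of the allyl and vinyl arms, which sit trans-diequatorial on ring B, closes ring A as the trans-fused Δ1-cyclohexene; the exocyclic 1,1-disubstituted alkene and the tetrasubstituted enol ether are poor metathesis partners.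

Step 8
Reactants: 11 (5S,10S)-7-[tert-butyl(dimethyl)silyl]oxydrima-1,7,9(11)-triene
Product: 12 (5S,10S)-drima-1,7,9(11)-trien-7-yl trifluoromethanesulfonate
Conditions: CsF, PhNTf2, DME, rt
Reagents that add atoms: N-phenylbis(trifluoromethanesulfonimide), O=S(=O)(N(c1ccccc1)S(=O)(=O)C(F)(F)F)C(F)(F)F
Why: Fluoride-induced desilylation with in situ O-triflation converts the regiodefined silyl enol ether into the enol triflate without moving the double bond.

Step 9
Reactants: 12 (5S,10S)-drima-1,7,9(11)-trien-7-yl trifluoromethanesulfonate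
Product: 13 (5S,10S)-drima-1,7,9(11)-triene
Conditions: Pd(OAc)2 (5 mol %), PPh3, HCO2H, Bu3N, DMF, 60 °C
Reagents that add atoms: none
Why: Palladium-catalysed formate reduction of the enol triflate replaces OTf by H with retention of the C7=C8 position.

Step 10
Reactants: 13 (5S,10S)-drima-1,7,9(11)-triene
Product: 15 (5S,9S,10S)-drima-1,7-dien-11-ol, via B-alkyl-9-BBN adduct 14 (not isolated)
Conditions: 9-BBN, THF, 0 °C → rt; then NaOH, H2O2, 0 °C
Reagents that add atoms: hydrogen peroxide, OO
Why: Hydroboration–oxidation in which 9-BBN should add boron to the terminal C11 of the exocyclic methylene and hydrogen to C9 from the α-face, anti to the axial C10 methyl, setting 9S; the cis-disubstituted and trisubstituted ring alkenes react far more slowly with 9-BBN.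

Step 11
Reactants: 15 (5S,9S,10S)-drima-1,7-dien-11-ol
Product: 16 (−)-drimenol, (5S,9S,10S)-drim-7-en-11-ol
Conditions: H2 (1 atm), RhCl(PPh3)3 (10 mol %), benzene/EtOH, rt
Reagents that add atoms: none
Why: Wilkinson hydrogenation reduces the cis-disubstituted Δ1 alkene and spares the trisubstituted Δ7 alkene, as in the selective 1,2-reduction of steroidal 1,4-dien-3-ones.

Step 12
Reactants: 16 (−)-drimenol
Product: 17 (5S,9S,10S)-11-iododrim-7-ene
Conditions: I2, PPh3, imidazole, CH2Cl2, 0 °C → rt
Reagents that add atoms: iodine, II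
Why: Appel-type iodination converts the primary alcohol to the iodide by SN2 at C11 without touching the stereocentres.

Step 13
Reactants: 17 (5S,9S,10S)-11-iododrim-7-ene
Product: 18 2-[(5S,9S,10R)-drim-7-en-11-yl]-4,4,5,5-tetramethyl-1,3,2-dioxaborolane
Conditions: B2pin2, CuI (10 mol %), PPh3, LiOMe, DMF, rt
Reagents that add atoms: bis(pinacolato)diboron, CC1(C)OB(OC1(C)C)B1OC(C)(C)C(C)(C)O1
Why: Copper-catalysed borylation of a primary alkyl iodide gives the pinacol boronate under mild conditions that tolerate the alkene.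

Step 14
Reactants: 19 1,4-dimethoxybenzene; 20 geranyl bromide, (2E)-1-bromo-3,7-dimethylocta-2,6-diene
Product: 22 2-[(2E)-3,7-dimethylocta-2,6-dien-1-yl]-1,4-dimethoxybenzene, via 2,5-dimethoxyphenyllithium 21 (not isolated)
Conditions: n-BuLi, TMEDA, Et2O, 0 °C → rt; then 20, −78 °C → rt
Reagents that add atoms: none
Why: Directed ortho-lithiation followed by SN2 alkylation with the primary allylic bromide keeps the (E)-alkene and installs the masked hydroquinone.

Step 15
Reactants: 22 2-[(2E)-3,7-dimethylocta-2,6-dien-1-yl]-1,4-dimethoxybenzene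
Product: 23 (2E,6E)-8-(2,5-dimethoxyphenyl)-2,6-dimethylocta-2,6-dien-1-ol
Conditions: SeO2 (cat.), t-BuOOH, CH2Cl2, rt
Reagents that add atoms: tert-butyl hydroperoxide, CC(C)(C)OO
Why: Sharpless-type catalytic SeO2 allylic oxidation attacks the (E)-methyl of the terminal trisubstituted alkene (ene/[2,3] sequence), giving the (E)-allylic alcohol.

Step 16
Reactants: 23 (2E,6E)-8-(2,5-dimethoxyphenyl)-2,6-dimethylocta-2,6-dien-1-ol
Product: 24 (2R,6E)-8-(2,5-dimethoxyphenyl)-2,6-dimethyloct-6-en-1-ol
Conditions: H2 (50 atm), Ru(OAc)2[(R)-BINAP] (1 mol %), MeOH, rt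
Reagents that add atoms: none
Why: Hydroxyl-directed Noyori hydrogenation reduces only the allylic-alcohol alkene and sets C13 by catalyst control; (R)-BINAP is chosen by analogy with the geraniol/citronellol facial correlation.

Step 17
Reactants: 24 (2R,6E)-8-(2,5-dimethoxyphenyl)-2,6-dimethyloct-6-en-1-ol
Product: 25 (2R,6E)-8-(2,5-dimethoxyphenyl)-2,6-dimethyloct-6-en-1-yl N,N-di(propan-2-yl)carbamate
Conditions: ClC(O)N(iPr)2, Et3N, CH2Cl2, reflux
Reagents that add atoms: N,N-diisopropylcarbamoyl chloride, CC(C)N(C(C)C)C(Cl)=O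
Why: Carbamoylation of the primary alcohol installs the Hoppe directing/leaving group for the homologation.

Step 18
Reactants: 25 (2R,6E)-8-(2,5-dimethoxyphenyl)-2,6-dimethyloct-6-en-1-yl N,N-di(propan-2-yl)carbamate; 18 2-[(5S,9S,10R)-drim-7-en-11-yl]-4,4,5,5-tetramethyl-1,3,2-dioxaborolane
Product: 29 (2R,3R,7E)-9-(2,5-dimethoxyphenyl)-3,7-dimethyl-1-[(1S,4aS,8aS)-2,5,5,8a-tetramethyl-1,4,4a,5,6,7,8,8a-octahydronaphthalen-1-yl]non-7-en-2-ol, via lithiated carbamate 26 (not isolated), via boronate complex 27 (not isolated), via secondary boronic ester 28 (not isolated)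
Conditions: s-BuLi, (+)-sparteine, Et2O, −78 °C; then 18, −78 °C; MgBr2·OEt2, reflux; then NaOH, H2O2, 0 °C → rt
Reagents that add atoms: hydrogen peroxide, OO
Why: Hoppe–Aggarwal lithiation–borylation: sparteine-controlled removal of one diastereotopic O–CH2 proton, borylation with retention, stereoinvertive 1,2-shift of the drimenyl CH2 group and oxidation with retention should give the 12R carbinol by reagent control, forming the C11–C12 bond.

Step 19
Reactants: 29 the (12R,13R)-alcohol
Product: 30 (12R,13R)-hydrogen sulfate of 29, dimethoxyarene retained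
Conditions: SO3·pyridine, pyridine, rt
Reagents that add atoms: sulfur trioxide–pyridine complex, O=S(=O)([O-])[n+]1ccccc1
Why: O-sulfation of the only hydroxyl group with SO3·pyridine proceeds with retention at C12; the dimethoxyarene is not sulfonated under these conditions.

Step 20
Reactants: 30 the dimethoxyaryl hydrogen sulfate
Product: 31 2-substituted 1,4-benzoquinone hydrogen sulfate
Conditions: (NH4)2Ce(NO3)6, MeCN/H2O, 0 °C
Reagents that add atoms: water, O
Why: CAN oxidative demethylation of the 2-alkyl-1,4-dimethoxybenzene gives the quinone; isolated trisubstituted alkenes and the sulfate monoester should survive the short, cold treatment.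

Step 21
Reactants: 31 the quinone hydrogen sulfate
Product: 32 target
Conditions: Na2S2O4, THF/H2O, rt
Reagents that add atoms: none
Why: Dithionite reduction of the quinone to the hydroquinone under near-neutral aqueous conditions leaves the alkyl sulfate and both alkenes untouched.

**Compound list**

1 | 2,2-dimethylpent-4-enal | C=CCC(C)(C)C=O | starting material
2 | 2-(triphenyl-λ5-phosphanylidene)propanal | CC(C=O)=P(c1ccccc1)(c1ccccc1)c1ccccc1 | starting material
3 | (2E)-2,4,4-trimethylhepta-2,6-dienal | O=C/C(C)=C/C(C)(C)CC=C | intermediate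
4 | 1-bromobut-2-yne | CC#CCBr | starting material
5 | acetaldehyde | CC=O | starting material
6 | (±)-3-methylpenta-3,4-dien-2-ol | CC(O)C(C)=C=C | intermediate
7 | 3-methylpenta-3,4-dien-2-one | CC(=O)C(C)=C=C | intermediate
8 | tert-butyl(dimethyl)[(3-methylpenta-1,3,4-trien-2-yl)oxy]silane | C=C(O[Si](C)(C)C(C)(C)C)C(C)=C=C | intermediate
9 | (1S,6S)-4-[tert-butyl(dimethyl)silyl]oxy-1,3-dimethyl-2-methylidene-6-(2-methylpent-4-en-2-yl)cyclohex-3-ene-1-carbaldehyde | CC1=C(O[Si](C)(C)C(C)(C)C)C[C@@H](C(C)(C)CC=C)[C@](C)(C=O)C1=C | intermediate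
10 | tert-butyl{[(4S,5S)-4-ethenyl-2,4-dimethyl-3-methylidene-5-(2-methylpent-4-en-2-yl)cyclohex-1-en-1-yl]oxy}dimethylsilane | CC1=C(O[Si](C)(C)C(C)(C)C)C[C@@H](C(C)(C)CC=C)[C@](C)(C=C)C1=C | intermediate
11 | (5S,10S)-7-[tert-butyl(dimethyl)silyl]oxydrima-1,7,9(11)-triene | CC1=C(O[Si](C)(C)C(C)(C)C)C[C@H]2C(C)(C)CC=C[C@]2(C)C1=C | intermediate
12 | (5S,10S)-drima-1,7,9(11)-trien-7-yl trifluoromethanesulfonate | CC1=C(OS(=O)(=O)C(F)(F)F)C[C@H]2C(C)(C)CC=C[C@]2(C)C1=C | intermediate
13 | (5S,10S)-drima-1,7,9(11)-triene | CC1=CC[C@H]2C(C)(C)CC=C[C@]2(C)C1=C | intermediate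
14 | 9-[(5S,9S,10R)-drima-1,7-dien-11-yl]-9-borabicyclo[3.3.1]nonane | CC1=CC[C@H]2C(C)(C)CC=C[C@]2(C)[C@H]1CB1C2CCCC1CCC2 | intermediate (not isolated)
15 | (5S,9S,10S)-drima-1,7-dien-11-ol | CC1=CC[C@H]2C(C)(C)CC=C[C@]2(C)[C@H]1CO | intermediate
16 | (−)-drimenol, (5S,9S,10S)-drim-7-en-11-ol | CC1=CC[C@H]2C(C)(C)CCC[C@]2(C)[C@H]1CO | intermediate
17 | (5S,9S,10S)-11-iododrim-7-ene | CC1=CC[C@H]2C(C)(C)CCC[C@]2(C)[C@H]1CI | intermediate
18 | 2-[(5S,9S,10R)-drim-7-en-11-yl]-4,4,5,5-tetramethyl-1,3,2-dioxaborolane | CC1=CC[C@H]2C(C)(C)CCC[C@]2(C)[C@H]1CB1OC(C)(C)C(C)(C)O1 | intermediate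
19 | 1,4-dimethoxybenzene | COc1ccc(OC)cc1 | starting material
20 | geranyl bromide, (2E)-1-bromo-3,7-dimethylocta-2,6-diene | CC(C)=CCC/C(C)=C/CBr | starting material
21 | (2,5-dimethoxyphenyl)lithium | [Li]c1cc(OC)ccc1OC | intermediate (not isolated)
22 | 2-[(2E)-3,7-dimethylocta-2,6-dien-1-yl]-1,4-dimethoxybenzene | COc1ccc(OC)c(C/C=C(\C)CCC=C(C)C)c1 | intermediate
23 | (2E,6E)-8-(2,5-dimethoxyphenyl)-2,6-dimethylocta-2,6-dien-1-ol | COc1ccc(OC)c(C/C=C(\C)CC/C=C(\C)CO)c1 | intermediate
24 | (2R,6E)-8-(2,5-dimethoxyphenyl)-2,6-dimethyloct-6-en-1-ol | COc1ccc(OC)c(C/C=C(\C)CCC[C@@H](C)CO)c1 | intermediate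
25 | (2R,6E)-8-(2,5-dimethoxyphenyl)-2,6-dimethyloct-6-en-1-yl N,N-di(propan-2-yl)carbamate | COc1ccc(OC)c(C/C=C(\C)CCC[C@@H](C)COC(=O)N(C(C)C)C(C)C)c1 | intermediate
26 | (1R,2R,6E)-8-(2,5-dimethoxyphenyl)-1-lithio-2,6-dimethyloct-6-en-1-yl N,N-di(propan-2-yl)carbamate (sparteine complex) | COc1ccc(OC)c(C/C=C(\C)CCC[C@@H](C)[C@@H]([Li])OC(=O)N(C(C)C)C(C)C)c1 | intermediate (not isolated)
27 | lithium boronate complex of 26 with 18 (B bears pinacolate, the drimenyl CH2 and the carbamoyloxy-substituted C12) | [Li+].COc1ccc(OC)c(C/C=C(\C)CCC[C@@H](C)[C@H](OC(=O)N(C(C)C)C(C)C)[B-]2(C[C@H]3C(C)=CC[C@H]4C(C)(C)CCC[C@]34C)OC(C)(C)C(C)(C)O2)c1 | intermediate (not isolated)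
28 | (12R,13R)-secondary pinacol boronic ester (Bpin on C12 in place of OH of 29) | CC1=CC[C@H]2C(C)(C)CCC[C@]2(C)[C@H]1C[C@@H](B3OC(C)(C)C(C)(C)O3)[C@H](C)CCC/C(C)=C/Cc1cc(OC)ccc1OC | intermediate (not isolated)
29 | (2R,3R,7E)-9-(2,5-dimethoxyphenyl)-3,7-dimethyl-1-[(1S,4aS,8aS)-2,5,5,8a-tetramethyl-1,4,4a,5,6,7,8,8a-octahydronaphthalen-1-yl]non-7-en-2-ol | CC1=CC[C@H]2C(C)(C)CCC[C@]2(C)[C@H]1C[C@@H](O)[C@H](C)CCC/C(C)=C/Cc1cc(OC)ccc1OC | intermediate
30 | hydrogen sulfate of 29 (O-sulfated at C12, dimethoxyarene) | CC1=CC[C@H]2C(C)(C)CCC[C@]2(C)[C@H]1C[C@@H](OS(=O)(=O)O)[C@H](C)CCC/C(C)=C/Cc1cc(OC)ccc1OC | intermediate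
31 | corresponding 2-alkyl-1,4-benzoquinone hydrogen sulfate | CC1=CC[C@H]2C(C)(C)CCC[C@]2(C)[C@H]1C[C@@H](OS(=O)(=O)O)[C@H](C)CCC/C(C)=C/CC1=CC(=O)C=CC1=O | intermediate
32 | target | CC1=CC[C@H]2C(C)(C)CCC[C@]2(C)[C@H]1C[C@@H](OS(=O)(=O)O)[C@H](C)CCC/C(C)=C/Cc1cc(O)ccc1O | target

**Step count and risks**

Total step count: 21. Longest linear sequence: 16 steps (steps 2–13, then 18–21).

Steps most likely to fail:

1. Step 5 (key cycloaddition). The bulky chiral Lewis acid may not activate the neopentyl-flanked, trisubstituted enal at temperatures the silyl dienol ether tolerates. 1,2-Attack on the complexed formyl group (Mukaiyama aldol) may outrun bond formation at C5, or face discrimination may be poor. The fallback gives up catalyst control. It sets out from 3 and 8, which are heated without catalyst (toluene, 130 °C, sealed tube, BHT; thermal Diels–Alder of a 2-silyloxydiene with an enal) to give 9 as a racemate with its enantiomer, ent-adduct F1. The racemate is condensed with (1R,2R)-N,N′-dimethyl-1,2-diphenylethane-1,2-diamine (Et2O, 4 Å sieves) to the diastereomeric imidazolidines, aminal of 9 F2 and aminal of ent-9 F3. These are separated by chromatography, and F2 is hydrolysed on wet silica gel with a trace of acid at 0 °C. The fallback comes back to the route at 9.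

2. Step 18 (lithiation–borylation). s-BuLi/sparteine may remove the doubly activated ArCH2–CH= proton or an aryl proton instead of the O–CH2 proton. The lithiated carbamate may be mismatched with the neighbouring C13 centre, or the hindered boronate complex may not rearrange. The fallback sets out from 24 and 17. Alcohol 24 is oxidised (Dess–Martin) to (2R,6E)-8-(2,5-dimethoxyphenyl)-2,6-dimethyloct-6-enal F4. Iodide 17 is converted by iodine–lithium exchange (t-BuLi, Et2O, −78 °C) to drimenyllithium F5, which is added to F4. This should give 29 mixed with its C12 epimer, 12-epi-alcohol F6, since the Felkin bias of an α-methyl aldehyde is weak. The mixture is oxidised (Dess–Martin) to the C12 ketone F7 and reduced with BH3·SMe2 and (S)-Me-CBS, where reagent control should give the 12R alcohol. The fallback comes back to the route at 29.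

3. Step 4 (silyl dienol ether from the allenyl ketone). The amine base may add to the allenone, or the allenone may oligomerise before O-silylation. The fallback drops the C7 oxygen. It sets out from 6, which is dehydrated (Burgess reagent, benzene, 50 °C) to 3-methylpenta-1,2,4-triene F8. Cycloaddition of F8 with 3 under the conditions of step 5 should give (1S,6S)-1,3-dimethyl-2-methylidene-6-(2-methylpent-4-en-2-yl)cyclohex-3-ene-1-carbaldehyde F9. Regiochemistry then rests on the allenic terminus behaving as a 1-donor and on the steric match of the CH2 terminus with the neopentyl β-carbon. Wittig methylenation of F9 gives the tetraene F10, and ring-closing metathesis (Grubbs II) comes back to the route at 13, so steps 8 and 9 are not needed.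

**Further compounds**

F1 | step 5 | (1R,6R)-enantiomer of 9 | CC1=C(O[Si](C)(C)C(C)(C)C)C[C@H](C(C)(C)CC=C)[C@@](C)(C=O)C1=C
F2 | step 5 | (4R,5R)-1,3-dimethyl-4,5-diphenylimidazolidin-2-yl aminal of 9 | CC1=C(O[Si](C)(C)C(C)(C)C)C[C@@H](C(C)(C)CC=C)[C@](C)(C2N(C)[C@H](c3ccccc3)[C@@H](c3ccccc3)N2C)C1=C
F3 | step 5 | (4R,5R)-1,3-dimethyl-4,5-diphenylimidazolidin-2-yl aminal of ent-9 | CC1=C(O[Si](C)(C)C(C)(C)C)C[C@H](C(C)(C)CC=C)[C@@](C)(C2N(C)[C@H](c3ccccc3)[C@@H](c3ccccc3)N2C)C1=C
F4 | step 18 | (2R,6E)-8-(2,5-dimethoxyphenyl)-2,6-dimethyloct-6-enal | O=C[C@H](C)CCC/C(C)=C/Cc1cc(OC)ccc1OC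
F5 | step 18 | [(5S,9S,10R)-drim-7-en-11-yl]lithium | [Li]C[C@H]1C(C)=CC[C@H]2C(C)(C)CCC[C@]12C
F6 | step 18 | (12S,13R)-epimer of 29 | CC1=CC[C@H]2C(C)(C)CCC[C@]2(C)[C@H]1C[C@H](O)[C@H](C)CCC/C(C)=C/Cc1cc(OC)ccc1OC
F7 | step 18 | C12 ketone corresponding to 29 | CC1=CC[C@H]2C(C)(C)CCC[C@]2(C)[C@H]1CC(=O)[C@H](C)CCC/C(C)=C/Cc1cc(OC)ccc1OC
F8 | step 4 | 3-methylpenta-1,2,4-triene | C=CC(C)=C=C
F9 | step 4 | (1S,6S)-1,3-dimethyl-2-methylidene-6-(2-methylpent-4-en-2-yl)cyclohex-3-ene-1-carbaldehyde | CC1=CC[C@@H](C(C)(C)CC=C)[C@](C)(C=O)C1=C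
F10 | step 4 | (5S,6S)-6-ethenyl-1,6-dimethyl-2-methylidene-5-(2-methylpent-4-en-2-yl)cyclohex-3-ene, written as 4-ethenyl-2,4-dimethyl-3-methylidene-5-(2-methylpent-4-en-2-yl)cyclohex-1-ene | CC1=CC[C@@H](C(C)(C)CC=C)[C@](C)(C=C)C1=C
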